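(The runs stem from a simulated flask for substances that don't exist; the scatter is artificial.)

The pitfall in these runs was to read them in the unit they are printed in: counted per substrate charged, the last readings stand at 22 %, 22 % and 19 %, and the partner seems to matter little.

| flask | substrate | partner | remark | time |
|---|---|---|---|---|
| midnight | 0.10 M | 0.095 M | run made earlier |  |
| dusk | 0.10 M | 0.048 M | run made earlier |  |
| noon | 0.10 M | 0.071 M | run made earlier |  |
| north-west | 0.10 M (fed, over 20 s) | 0.0950 M | all else is in the flask from the start; the feed brings no volume worth counting | 5.0 min |
| south | 0.10 M | 0.0950 M (fed, over 3.0 min) | all else is in the flask from the start; the feed brings no volume worth counting | 5.0 min |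
| east | 0.10 M (in portions, 2, over 3.0 min) | 0.0950 M | first portion at the start, last at 3.0 min | 5.0 min |
| south-west | 0.10 M (fed, over 3.0 min) | 0.0950 M | all else is in the flask from the start; the feed brings no volume worth counting | 5.0 min |
| north-east | 0.10 M | 0.0950 M | everything together at the start | 5.0 min |

| run | time / min | target / % |
|---|---|---|
| midnight | 0.250 | 8 |
| midnight | 0.500 | 14 |
| midnight | 1.33 | 20 |
| midnight | 3.00 | 22 |
| dusk | 1.33 | 13 |
| dusk | 2.50 | 17 |
| dusk | 4.00 | 17 |
| dusk | 5.00 | 19 |
| noon | 1.33 | 17 |
| noon | 2.50 | 22 |
| noon | 4.00 | 22 |
| noon | 5.00 | 22 |

(scatter of a reading: 1.5 percentage points)

- what was read earlier has a scatter of 1.5 percentage points, one standard deviation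
- a reading or a percentage of target counts all its forms, free or not

1. the best flask by amount of target, in percent of the substrate charged; "all alike" if 1.5 percentage points covers them all (north-west / south / east / south-west / north-east / all alike)
2. amount of target at the end, in percent of the substrate charged, north-west
3. amount of target at the end, in percent of the substrate charged, south
4. amount of target at the end, in percent of the substrate charged, east
5. amount of target at the end, in percent of the substrate charged, south-west
6. amount of target at the end, in percent of the substrate charged, north-east

So I recounted the last readings per partner charged. Dusk's partner yield, the target formed per partner charged (the yield on the limiting reagent), read 39.6 %, noon's read 31.0 % and midnight's read 23.2 %. Dusk's reading stood higher than midnight's by 16 percentage points, against a scatter of about 3.1 points on dusk's reading, so in these runs a smaller partner charge gave a larger partner yield.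

But the new flasks differ in how the partner stands in them. South feeds it over 3.0 min, and even with none consumed its level reaches dusk's charge after 1.52 min. So I carried dusk's yield to south and reckoned 37.6 % of the substrate charged. North-west, east, south-west and north-east hold the full partner charge from the start, so I put them at about midnight's 22 % or below, and I chose south.

The forecast, made from the same runs, differed from my reckoning. It chose south-west at 33 %, with east at 30 %, north-west at 24 %, north-east at 22 % and south at 19 %, holding that “selectivity depends mainly on substrate level”.

The best flask was south at 31.1 %, ahead of north-east at 23.1 %, north-west at 22.4 %, south-west at 13.4 % and east at 8.66 %.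

    crystals ⇌ target, rate k1*(cs1 - [target]) while solid is left; crystals form when [target] > cs1 (solubility = 5.80 mM, k = 0.810 s⁻¹)
    partner → decomposed reagent (k = 7.00 × 10⁻⁴ s⁻¹)
    substrate + partner → target (k = 0.150 L mol⁻¹ s⁻¹)
    substrate + 2 partner → side product (k = 2.40 L² mol⁻² s⁻¹)
    partner + target → over-reaction product (k = 0.560 L mol⁻¹ s⁻¹)

Mean partner over the first 3.0 min was 0.0178 M in south, against 0.0490 M in south-west. South's partner yield came to 32.7 %, below the 39.6 % I carried from dusk, and south-west's came to 14.1 %. The neighbour of south with 0.24 M of partner gave 9.19 % of target, a partner yield of 3.83 %.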